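**Strategy.** The route rests on inserting C10, already brominated, between the carbonyl carbon C9 and quaternary C11 of ring A. A six-membered C9 ketone would enolise toward C8 (α to C=O and allylic to C7=C14), so C10–Br is not made by α-bromination. Instead, dibromomethyllithium adds to the C9 carbonyl of a ring-A cyclopentanone and the derived β-oxido carbenoid shifts C11, enlarging ring A to the cyclohexanone with bromine on the new carbon in one operation. The precursor is the spiro[4.5] ketone 18, which carries C7=C14H2, the C9 carbonyl, C11Me2, the C6 spiro centre and the complete ring-B array (C2–Br, C3(Me)Cl).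

Key step: step 13

**Remarks on the chemistry**
- Chamigrane numbering is used from 13 on: spiro C6; ring B C1–C5; ring A C7–C11; C14 is the exocyclic methylene carbon. In the spiro[4.5]decane names of 8–12, C1, C3, C4, C5 and C7=C8 correspond to chamigrane C7, C9, C11, C6 and C2=C3.
- Assumption: intermolecular BrCl addition to the ring-B alkene would open the bromonium ion through a chair with C7, not CMe2, axial and so place Br syn to C7 (the wrong diastereomer); steps 7–9 therefore deliver the C3 heteroatom from C7.
- Assumption: the sense of induction in step 3 is assigned by analogy with the 2-alkylcyclohexanone series; the antipodal ligand is used if the S ketone does not result.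
- Compounds 9–17 are carried as epimer mixtures at C9 (and at C7 in 12–14 and 16); both centres are erased later (steps 10 and 12).
- Ketone 23 is expected together with its C10 epimer (F3 below); the two interconvert through the enol.

**Route**

Step 1
Reactants: 1 4,4-dimethylcyclopent-2-en-1-one; 2 4-bromo-2-methylbut-1-ene
Product: 4 4,4-dimethyl-5-(3-methylbut-3-en-1-yl)cyclopent-2-en-1-one (racemic), via lithium dienolate 3 (not isolated)
Conditions: LDA, THF, −78 °C; then 2 (1.5 equiv), DMPU, −78 → 0 °C
Reagents that add atoms: none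
Why: Enolate alkylation: the γ-carbon is quaternary, so LDA can deprotonate only C5, and the cross-conjugated dienolate 3 is C-alkylated by the primary bromide, DMPU favouring SN2 over E2.

Step 2
Reactants: 4 4,4-dimethyl-5-(3-methylbut-3-en-1-yl)cyclopent-2-en-1-one
Product: 6 allyl 3,3-dimethyl-2-(3-methylbut-3-en-1-yl)cyclopenta-1,4-dien-1-yl carbonate, via lithium dienolate 5 (not isolated)
Conditions: LDA, THF, −78 °C; TMEDA; allyl chloroformate, −78 °C
Reagents that add atoms: allyl chloroformate, C=CCOC(=O)Cl
Why: Enol carbonate formation: the remaining C5–H is removed and the fully substituted dienolate 5 is O-acylated by the chloroformate, which erases the racemic centre of 4.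

Step 3
Reactants: 6 allyl 3,3-dimethyl-2-(3-methylbut-3-en-1-yl)cyclopenta-1,4-dien-1-yl carbonate
Product: 7 (S)-5-allyl-4,4-dimethyl-5-(3-methylbut-3-en-1-yl)cyclopent-2-en-1-one
Conditions: Pd2(dba)3 (2.5 mol %), (R)-(CF3)3-t-BuPHOX (6 mol %), toluene, 30 °C
Reagents that add atoms: none
Why: Pd-catalysed decarboxylative asymmetric allylic alkylation of an enol carbonate: loss of CO2 gives a Pd(allyl) enolate that couples at the enolate carbon to form quaternary C6 next to CMe2, the chiral PHOX ligand choosing the enolate face (S).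

Step 4
Reactants: 7 (S)-5-allyl-4,4-dimethyl-5-(3-methylbut-3-en-1-yl)cyclopent-2-en-1-one
Product: 8 (5S)-4,4,8-trimethylspiro[4.5]deca-2,7-dien-1-one
Conditions: Grubbs II catalyst (3 mol %), CH2Cl2, 40 °C
Reagents that add atoms: none
Why: Ring-closing olefin metathesis of the allyl and 1,1-disubstituted alkenes closes ring B as the trisubstituted C2=C3 cyclohexene with loss of ethene, while the hindered enone alkene stays inert.

Step 5
Reactants: 8 (5S)-4,4,8-trimethylspiro[4.5]deca-2,7-dien-1-one
Product: 10 (5S)-3-hydroxy-4,4,8-trimethylspiro[4.5]dec-7-en-1-one (C3 epimers), via β-boryl ketone 9 (not isolated)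
Conditions: B2pin2, CuCl (5 mol %), DPEphos, NaOt-Bu (cat.), MeOH, THF, 23 °C; then NaBO3·4H2O, THF/H2O, 23 °C
Reagents that add atoms: bis(pinacolato)diboron, CC1(C)OB(OC1(C)C)B1OC(C)(C)C(C)(C)O1 (boron of 9); sodium perborate, [Na+].[Na+].O[B-]1(O)OO[B-](O)(O)OO1 (oxygen of 10)
Why: Copper-catalysed conjugate borylation of the enone (the isolated ring-B alkene does not react) followed by C–B oxidation places oxygen on C9; its configuration is irrelevant because C9 becomes a ketone in step 12.

Step 6
Reactants: 10 (5S)-3-hydroxy-4,4,8-trimethylspiro[4.5]dec-7-en-1-one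
Product: 11 (5S)-3-(tert-butyldimethylsilyloxy)-4,4,8-trimethylspiro[4.5]dec-7-en-1-one (C3 epimers)
Conditions: TBSOTf, 2,6-lutidine, CH2Cl2, −78 → 0 °C
Reagents that add atoms: tert-butyldimethylsilyl triflate, CC(C)(C)[Si](C)(C)OS(=O)(=O)C(F)(F)F
Why: Silyl ether formation with the reactive triflate protects the hindered C9 hydroxyl, so the C7 and C9 oxygens can be handled separately.

Step 7
Reactants: 11 (5S)-3-(tert-butyldimethylsilyloxy)-4,4,8-trimethylspiro[4.5]dec-7-en-1-one
Product: 12 (5S)-3-(tert-butyldimethylsilyloxy)-4,4,8-trimethylspiro[4.5]dec-7-en-1-ol (C1 and C3 epimers)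
Conditions: NaBH4, MeOH, 0 °C
Reagents that add atoms: none
Why: Borohydride reduction of the cyclopentanone gives the C7 carbinol that acts as internal nucleophile in step 8; either C7 epimer can reach C3 by ring-A puckering, and the centre is erased in step 10.

Step 8
Reactants: 12 (5S)-3-(tert-butyldimethylsilyloxy)-4,4,8-trimethylspiro[4.5]dec-7-en-1-ol
Product: 13 (2R,3R,6S)-2-bromo-9-(tert-butyldimethylsilyloxy)-3,7-epoxy-10,14-dinorchamigrane (2-oxabicyclo[2.2.2]octane; O bridges C7 and C3 on the C7 face of ring B, Br on C2 anti to O; C7 and C9 epimers)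
Conditions: NBS, CH2Cl2, 0 °C, dark
Reagents that add atoms: N-bromosuccinimide, O=C1CCC(=O)N1Br
Why: Bromoetherification of the cineole type: the C7 hydroxyl, held on one face of ring B by the spiro centre, opens the bromonium ion at tertiary C3 through a boat, so C3–O is syn to C7 and C2–Br is anti to it, which sets C2 and the C3 face relative to C6.

Step 9
Reactants: 13 (2R,3R,6S)-2-bromo-9-(tert-butyldimethylsilyloxy)-3,7-epoxy-10,14-dinorchamigrane
Product: 14 (2R,3R,6S)-2-bromo-9-(tert-butyldimethylsilyloxy)-3-chloro-10,14-dinorchamigran-7-ol (C7 and C9 epimers)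
Conditions: TiCl4 (1.5 equiv), CH2Cl2, −78 °C; aq. NaHCO3
Reagents that add atoms: titanium tetrachloride, Cl[Ti](Cl)(Cl)Cl
Why: Lewis-acid cleavage of a tertiary alkyl ether to the tertiary chloride: the Ti-bound C3–O bond ionises with help from the antiperiplanar C2–Br (bromonium ion), chloride then enters C3 on the face the oxygen left (retention by double inversion, trans Br/Cl), and the secondary C7–O bond is not cleaved.

Step 10
Reactants: 14 (2R,3R,6S)-2-bromo-9-(tert-butyldimethylsilyloxy)-3-chloro-10,14-dinorchamigran-7-ol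
Product: 15 (2R,3R,6S)-2-bromo-9-(tert-butyldimethylsilyloxy)-3-chloro-10,14-dinorchamigran-7-one (C9 epimers)
Conditions: Dess–Martin periodinane, NaHCO3, CH2Cl2, 0 → 23 °C
Reagents that add atoms: none
Why: Dess–Martin oxidation of the secondary alcohol under buffered, non-basic conditions leaves both halides and the silyl ether untouched.

Step 11
Reactants: 15 (2R,3R,6S)-2-bromo-9-(tert-butyldimethylsilyloxy)-3-chloro-10,14-dinorchamigran-7-one
Product: 17 (2R,3R,6R)-2-bromo-3-chloro-10-norchamigr-7(14)-en-9-ol (C9 epimers), via β-hydroxysilane 16 (not isolated)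
Conditions: Me3SiCH2MgCl, CeCl3, THF, −78 → 0 °C; then 48% aq. HF, MeCN, 23 °C
Reagents that add atoms: (trimethylsilyl)methylmagnesium chloride, C[Si](C)(C)C[Mg]Cl
Why: Peterson olefination: the weakly basic organocerium reagent adds to the hindered ketone without expelling the β-silyloxy group, and acid-promoted elimination of β-hydroxysilane 16 can give only the exocyclic C7=C14 alkene, HF removing the silyl ether in the same operation.

Step 12
Reactants: 17 (2R,3R,6R)-2-bromo-3-chloro-10-norchamigr-7(14)-en-9-ol
Product: 18 (2R,3R,6R)-2-bromo-3-chloro-10-norchamigr-7(14)-en-9-one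
Conditions: Dess–Martin periodinane, NaHCO3, CH2Cl2, 0 °C; used without acidic chromatography
Reagents that add atoms: none
Why: Buffered Dess–Martin oxidation gives the β,γ-unsaturated cyclopentanone under neutral conditions, so the exocyclic double bond should not move into conjugation.

Step 13
Reactants: 18 (2R,3R,6R)-2-bromo-3-chloro-10-norchamigr-7(14)-en-9-one; 19 dibromomethane
Product: 23 (2R,3R,6R,10R)-2,10-dibromo-3-chlorochamigr-7(14)-en-9-one, via lithium dibromomethyl carbinolate 20 (not isolated), via β-oxido carbenoid 21 (not isolated), via lithium bromo enolate 22 (not isolated)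
Conditions: 19 (1.4 equiv), LiTMP (1.2 equiv), THF, −95 °C; add 18; then LiTMP (2.2 equiv), −95 → −20 °C; AcOH, −78 °C
Reagents that add atoms: none
Why: Pre-formed, amide-free LiCHBr2 adds to the C9 carbonyl to give 20; LiTMP then removes the CHBr2 proton, and carbenoid 21 expels bromide as the antiperiplanar ring bond C9–C11 shifts to the carbenoid carbon, forming C10–C11 and leaving C9–C10 as the enolate double bond of 22. The closest known reaction type is the homologation of cyclic ketones to ring-enlarged α-halo ketones through dihalomethyllithium adducts (β-oxido carbenoid rearrangement). No ring is closed; ring A grows from five to six members by a 1,2-shift, so no cyclisation mode applies. The new stereocentre C10 arises only on C-protonation of 22 and is not controlled here (both epimers are expected and interconvert through the enol); it is fixed in step 14. The step needs addition to win over proton abstraction at the doubly activated C8, and C11 to migrate instead of C8: the first is served by the low basicity of the pre-formed carbenoid reagent at −95 °C (after addition no carbonyl is left for the second base to enolise), the second by the fully substituted C11 being a better migrating group than the primary allylic C8. Bromine thus arrives on C10 together with the inserted carbon, so neither a C8 enolate nor a Br+ source that could attack C7=C14 is involved.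

Step 14
Reactants: 23 (2R,3R,6R,10R)-2,10-dibromo-3-chlorochamigr-7(14)-en-9-one (with its C10 epimer)
Product: 24 (2R,3R,6R,9S,10R)-2,10-dibromo-3-chlorochamigr-7(14)-en-9-ol
Conditions: ketoreductase (panel-selected for the 10R ketone and 9S delivery), NADP+, i-PrOH, triethanolamine buffer pH 8, DMSO (10%), 30 °C
Reagents that add atoms: none
Why: Biocatalytic dynamic reductive kinetic resolution of an α-halo ketone: the C10 epimers interconvert through the enol, the enzyme reduces only the 10R epimer on the C9 face that gives the 9S alcohol cis to bromine, and a chiral reductant is needed because ring B is too remote to bias C10, so an achiral hydride would reduce both epimers.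

Step 15
Reactants: 24 (2R,3R,6R,9S,10R)-2,10-dibromo-3-chlorochamigr-7(14)-en-9-ol
Product: 25 (2R,3R,6R,9S,10R)-2,10-dibromo-3-chlorochamigr-7(14)-en-9-yl acetate
Conditions: Ac2O, DMAP, pyridine, CH2Cl2, 23 °C
Reagents that add atoms: acetic anhydride, CC(=O)OC(C)=O
Why: DMAP-catalysed acylation of the hindered axial alcohol; the cis bromohydrin cannot close to an epoxide under this mild base.

**Compound list**

1 | 4,4-dimethylcyclopent-2-en-1-one | O=C1C=CC(C)(C)C1 | starting material
2 | 4-bromo-2-methylbut-1-ene | CC(=C)CCBr | starting material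
3 | lithium 3,3-dimethylcyclopenta-1,4-dien-1-olate | [Li]OC1=CC(C)(C)C=C1 | intermediate (not isolated)
4 | 4,4-dimethyl-5-(3-methylbut-3-en-1-yl)cyclopent-2-en-1-one (racemic) | O=C1C=CC(C)(C)C1CCC(C)=C | intermediate
5 | lithium 3,3-dimethyl-2-(3-methylbut-3-en-1-yl)cyclopenta-1,4-dien-1-olate | [Li]OC1=C(CCC(C)=C)C(C)(C)C=C1 | intermediate (not isolated)
6 | allyl 3,3-dimethyl-2-(3-methylbut-3-en-1-yl)cyclopenta-1,4-dien-1-yl carbonate | C=CCOC(=O)OC1=C(CCC(C)=C)C(C)(C)C=C1 | intermediate
7 | (S)-5-allyl-4,4-dimethyl-5-(3-methylbut-3-en-1-yl)cyclopent-2-en-1-one | O=C1C=CC(C)(C)[C@@]1(CC=C)CCC(C)=C | intermediate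
8 | (5S)-4,4,8-trimethylspiro[4.5]deca-2,7-dien-1-one | O=C1C=CC(C)(C)[C@@]12CCC(C)=CC2 | intermediate
9 | (5S)-4,4,8-trimethyl-3-(4,4,5,5-tetramethyl-1,3,2-dioxaborolan-2-yl)spiro[4.5]dec-7-en-1-one (C3 epimers) | O=C1CC(B3OC(C)(C)C(C)(C)O3)C(C)(C)[C@@]12CCC(C)=CC2 | intermediate (not isolated)
10 | (5S)-3-hydroxy-4,4,8-trimethylspiro[4.5]dec-7-en-1-one (C3 epimers) | O=C1CC(O)C(C)(C)[C@@]12CCC(C)=CC2 | intermediate
11 | (5S)-3-(tert-butyldimethylsilyloxy)-4,4,8-trimethylspiro[4.5]dec-7-en-1-one (C3 epimers) | O=C1CC(O[Si](C)(C)C(C)(C)C)C(C)(C)[C@@]12CCC(C)=CC2 | intermediate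
12 | (5S)-3-(tert-butyldimethylsilyloxy)-4,4,8-trimethylspiro[4.5]dec-7-en-1-ol (C1 and C3 epimers) | OC1CC(O[Si](C)(C)C(C)(C)C)C(C)(C)[C@@]12CCC(C)=CC2 | intermediate
13 | (2R,3R,6S)-2-bromo-9-(tert-butyldimethylsilyloxy)-3,7-epoxy-10,14-dinorchamigrane (C7 and C9 epimers) | O1C2CC(O[Si](C)(C)C(C)(C)C)C(C)(C)[C@@]23CC[C@]1(C)[C@H](Br)C3 | intermediate
14 | (2R,3R,6S)-2-bromo-9-(tert-butyldimethylsilyloxy)-3-chloro-10,14-dinorchamigran-7-ol (C7 and C9 epimers) | OC1CC(O[Si](C)(C)C(C)(C)C)C(C)(C)[C@@]12CC[C@@](C)(Cl)[C@H](Br)C2 | intermediate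
15 | (2R,3R,6S)-2-bromo-9-(tert-butyldimethylsilyloxy)-3-chloro-10,14-dinorchamigran-7-one (C9 epimers) | O=C1CC(O[Si](C)(C)C(C)(C)C)C(C)(C)[C@@]12CC[C@@](C)(Cl)[C@H](Br)C2 | intermediate
16 | (2R,3R,6S)-2-bromo-9-(tert-butyldimethylsilyloxy)-3-chloro-14-(trimethylsilyl)-10-norchamigran-7-ol (C7 and C9 epimers) | C[Si](C)(C)CC1(O)CC(O[Si](C)(C)C(C)(C)C)C(C)(C)[C@@]12CC[C@@](C)(Cl)[C@H](Br)C2 | intermediate (not isolated)
17 | (2R,3R,6R)-2-bromo-3-chloro-10-norchamigr-7(14)-en-9-ol (C9 epimers) | C=C1CC(O)C(C)(C)[C@@]12CC[C@@](C)(Cl)[C@H](Br)C2 | intermediate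
18 | (2R,3R,6R)-2-bromo-3-chloro-10-norchamigr-7(14)-en-9-one | C=C1CC(=O)C(C)(C)[C@@]12CC[C@@](C)(Cl)[C@H](Br)C2 | intermediate
19 | dibromomethane | BrCBr | starting material
20 | lithium (2R,3R,6R)-2-bromo-3-chloro-9-(dibromomethyl)-10-norchamigr-7(14)-en-9-olate | C=C1CC(O[Li])(C(Br)Br)C(C)(C)[C@@]12CC[C@@](C)(Cl)[C@H](Br)C2 | intermediate (not isolated)
21 | C-lithiated carbinolate of 20 (β-oxido carbenoid, C(Li)Br2 on C9) | C=C1CC(O[Li])(C([Li])(Br)Br)C(C)(C)[C@@]12CC[C@@](C)(Cl)[C@H](Br)C2 | intermediate (not isolated)
22 | lithium (2R,3R,6R)-2,10-dibromo-3-chlorochamigra-7(14),9-dien-9-olate | C=C1CC(O[Li])=C(Br)C(C)(C)[C@@]12CC[C@@](C)(Cl)[C@H](Br)C2 | intermediate (not isolated)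
23 | (2R,3R,6R,10R)-2,10-dibromo-3-chlorochamigr-7(14)-en-9-one | C=C1CC(=O)[C@H](Br)C(C)(C)[C@@]12CC[C@@](C)(Cl)[C@H](Br)C2 | intermediate
24 | (2R,3R,6R,9S,10R)-2,10-dibromo-3-chlorochamigr-7(14)-en-9-ol | C=C1C[C@H](O)[C@H](Br)C(C)(C)[C@@]12CC[C@@](C)(Cl)[C@H](Br)C2 | intermediate
25 | (2R,3R,6R,9S,10R)-2,10-dibromo-3-chlorochamigr-7(14)-en-9-yl acetate | C=C1C[C@H](OC(C)=O)[C@H](Br)C(C)(C)[C@@]12CC[C@@](C)(Cl)[C@H](Br)C2 | target

**Step count.** Total: 15 steps. Longest linear sequence: 15 steps (fully linear from 1).

**Steps most likely to fail**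

Step 13. Proton transfer from C8 to the carbenoid reagent may compete with carbonyl addition, the carbinolate C–H may not be lithiated cleanly, or C8 may migrate in place of C11. The fallback sets out from 18 and 19 and returns at 23. LiCHBr2 is added as before, but the adduct is protonated and isolated as (2R,3R,6R)-2-bromo-3-chloro-9-(dibromomethyl)-10-norchamigr-7(14)-en-9-ol F1. Treatment with n-BuLi (2.2 equiv, THF, −95 °C) removes the hydroxyl proton and exchanges one bromine for lithium. The monobromo β-oxido carbenoid rearranges with C11 shift to the bromine-free ring-enlarged lithium enolate, lithium (2R,3R,6R)-2-bromo-3-chlorochamigra-7(14),9-dien-9-olate F2, whose double bond is fixed between C9 and C10. Bromination of this enolate at −78 °C with one equivalent of NBS places bromine on C10 and gives 23. The carbenoid is thus generated by halogen–metal exchange instead of deprotonation, and the bromine is introduced afterwards on a regiodefined enolate.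

Step 14. C10 epimerisation may be too slow at the pH the enzyme and the β,γ-enone tolerate, or the hindered ketone may be poorly accepted, so conversion stalls or stereocontrol is lost. The fallback sets out from 23 and returns at 24. The epimer mixture is reduced with (R)-Me-CBS oxazaborolidine (20 mol %) and BH3·SMe2 in toluene at −40 °C. Reagent control (C10 as the large group) delivers hydride to give the 9S alcohol, which for the 10R ketone coincides with the equatorial attack enforced by the axial C11 methyl, so 24 forms from that epimer. The mismatched epimer, (2R,3R,6R,10S)-2,10-dibromo-3-chlorochamigr-7(14)-en-9-one F3, should react slowly; it is recovered, re-equilibrated at C10 with a catalytic amine base and resubmitted. This replaces the dynamic enzymatic process by a catalyst-controlled kinetic selection with recycling.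

Step 9. Ionisation at C3 may proceed through an open cation (loss of configuration at C3 or E1 elimination), or the Lewis acid may remove the silyl ether. The fallback sets out from 13 and returns at 14. Acylative ether cleavage with acetyl chloride and catalytic ZnCl2 (CH2Cl2, 0 °C) activates the ether as an acyloxonium ion, and chloride enters C3 under the same bromine participation. The C7 oxygen leaves as an ester, giving (2R,3R,6S)-2-bromo-9-(tert-butyldimethylsilyloxy)-3-chloro-10,14-dinorchamigran-7-yl acetate F4. Methanolysis (K2CO3, MeOH, 0 °C) then returns 14.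

**Further compounds**

F1 | step 13 | (2R,3R,6R)-2-bromo-3-chloro-9-(dibromomethyl)-10-norchamigr-7(14)-en-9-ol | C=C1CC(O)(C(Br)Br)C(C)(C)[C@@]12CC[C@@](C)(Cl)[C@H](Br)C2
F2 | step 13 | lithium (2R,3R,6R)-2-bromo-3-chlorochamigra-7(14),9-dien-9-olate | C=C1CC(O[Li])=CC(C)(C)[C@@]12CC[C@@](C)(Cl)[C@H](Br)C2
F3 | step 14 | (2R,3R,6R,10S)-2,10-dibromo-3-chlorochamigr-7(14)-en-9-one | C=C1CC(=O)[C@@H](Br)C(C)(C)[C@@]12CC[C@@](C)(Cl)[C@H](Br)C2
F4 | step 9 | (2R,3R,6S)-2-bromo-9-(tert-butyldimethylsilyloxy)-3-chloro-10,14-dinorchamigran-7-yl acetate | CC(=O)OC1CC(O[Si](C)(C)C(C)(C)C)C(C)(C)[C@@]12CC[C@@](C)(Cl)[C@H](Br)C2
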